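(Its constants are invented; the rest is arithmetic.)

Starting material cannot become product in these flasks except by passing through the catalyst cycle, one molecule per turn.

    reagent + free catalyst ⇌ catalyst intermediate A (K1 = 19 M⁻¹, k1 = 3.5 M⁻¹ s⁻¹)
    scavenger + released group → scavenged by-product (k2 = 1.1 M⁻¹ s⁻¹)
    catalyst intermediate D → free catalyst + product (k3 = 1.5 s⁻¹)
    catalyst intermediate C → released group + catalyst intermediate D (k4 = 1.6 s⁻¹)
    reagent + released group ⇌ idle adduct, settled at all times (K5 = 7.4 M⁻¹)
    starting material + catalyst intermediate A ⇌ catalyst intermediate B (K6 = 4.4 M⁻¹, k6 = 210 M⁻¹ s⁻¹)
    catalyst intermediate B → catalyst intermediate C (k7 = 1.9 s⁻¹)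

| setting | violet | blue |
|---|---|---|
| starting material | 0.10 M | 0.10 M |
| reagent | 0.700 equiv | 0.700 equiv |
| scavenger | 0.500 equiv | 0.750 equiv |
| free catalyst | 1 mol% | 1 mol% |
| time | 3.0 min | 3.0 min |

- part of the starting material that has reacted at the end, violet
- part of the starting material that has reacted at the end, blue
- what raising the equivalents of scavenger from its lowest to its highest value here does to the part of the starting material that has reacted (changes below 5 percentage points count as none) (it rises / no change / it falls)

- amounts and yields of released group count idle adduct too
- run time (violet): 3.0 min

The cycle comes first in the reckoning. While the catalyst forms hold steady, the same net flux runs through every step of the cycle, so each form's amount divided by that flux is the time a turn spends there. Catalyst intermediates D, C and B take 0.667 s, 0.625 s and 0.526 s. But the binding of starting material is reversible, so catalyst intermediate A needs 1.24 s at the charged concentration. Step 1 runs back as well, so free catalyst takes 5.02 s at the charged concentration of reagent.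

An even spread would give every form the same time, and that is the zero of the scale. Free catalyst takes longer than any other form, so in this reckoning it is the resting state.

The sum of these times, catalyst charged over net flux, is the turnover time 8.08 s. Held at this starting value for the whole run, with the charges taken as undiminished, it gives 22.3 % for violet.

Scavenger appears nowhere in this sum. It touches the cycle through free released group, made at 1.24 × 10⁻⁴ M s⁻¹. That group's half-life against scavenger as charged, 0.21 min in violet, is shorter than the run, so this reckoning puts it near 0.00225 M in violet and 0.00150 M in blue. The reagent freed in blue adds about 0.12 percentage points, so this reckoning puts blue at 22.4 % and the trend reads no change.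

The forecast gives 19.2 % for violet and 19.4 % for blue, lower than this reckoning, and no change, noting: “Neither run exhausts its scavenger or reagent.”

The flasks give 19.3 % for violet and 19.4 % for blue, no change, with a shift of 0.05 points. In violet, the turnover time averaged over the run comes to 9.32 s, longer than the 8.08 s reckoned at the charges, and 68.7 % of the catalyst stands free at the end. In a neighbour flask, like violet but with 1.80 equiv of reagent, the turnover time at the charges reckons at 5.01 s, which held for the whole run gives 35.9 %, and that flask reaches 32.1 %.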